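**Assumption:** the SMILES is read as 19‑acetoxy‑ent‑labda‑8(17),13‑dien‑16,15‑olide (andrograpanin 19‑acetate; 4R,5S,9R,10S, labdane numbering used throughout). Bulk (−)‑andrographolide and 1,1‑dimethoxyethane are taken as purchasable.

## Retrosynthetic overview

1. All four stereocentres (C4, C5, C9, C10), rings A and B, the exocyclic alkene and the lactone ring are bought in andrographolide 1. No ring of the target is built.
2. The C3–H bond and the 19‑acetate are disconnected together to the 3,19‑O‑ethylidene acetal 5. A light‑driven hydrogen‑atom‑transfer isomerisation cleaves O–C3, forms C3–H and turns the acetal carbon into the acetate.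
3. The C12–H bond and the 13(14) alkene come from SN2′ hydride displacement of the 14‑acetate in 4.
4. Compound 4 comes from 1 and 2 by acetalisation of the 3,19‑diol and acetylation of 14‑OH in one flask.
5. Ring order: only a temporary 1,3‑dioxane is closed (step 1) and opened again (step 3).

## Route

**Step 1**
Reactants: 1 andrographolide; 2 1,1‑dimethoxyethane
Product: 4 14‑O‑acetyl‑3,19‑O‑ethylideneandrographolide, via ethylidene acetal 3 (not isolated)
Conditions: 2 (2 equiv), PPTS (10 mol%), THF, 40 °C; evaporate; then Ac2O (2 equiv), pyridine, DMAP (5 mol%), CH2Cl2, 0 °C to rt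
Reagents that add atoms: acetic anhydride, CC(=O)OC(C)=O
Why: Acid‑catalysed transacetalisation of the cis 3,19‑diol under thermodynamic control gives the 1,3‑dioxane with the methyl equatorial (acetal carbon R, erased again in step 3), then DMAP‑catalysed acetylation of the only free hydroxyl; the stereocentres of 1 are untouched.

**Step 2**
Reactants: 4 14‑O‑acetyl‑3,19‑O‑ethylideneandrographolide
Product: 5 14‑deoxy‑3,19‑O‑ethylideneandrographolide
Conditions: NaBH4 (1.2 equiv), THF/MeOH 5:1, −20 to 0 °C; aq. NH4Cl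
Reagents that add atoms: none
Why: SN2′ hydride reduction of a cyclic Morita–Baylis–Hillman‑type acetate: hydride adds to C12 of the α‑alkylidene lactone and the enolate expels the 14‑acetate (E1cB) to give the endocyclic butenolide; C14 becomes sp2, so no stereocentre is set.

**Step 3**
Reactants: 5 14‑deoxy‑3,19‑O‑ethylideneandrographolide
Product: 6 19‑acetoxy‑ent‑labda‑8(17),13‑dien‑16,15‑olide (target)
Conditions: 4CzIPN (2 mol%), quinuclidine (20 mol%), 1‑adamantanethiol (10 mol%), degassed MeCN (0.02 M), 450 nm LEDs, 50 °C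
Reagents that add atoms: none
Why: Proposed new method: a light‑driven, redox‑neutral isomerisation of an ethylidene acetal to a deoxy acetate, in which excited 4CzIPN oxidises quinuclidine to its radical cation, this abstracts the hydridic axial acetal C–H of 5, the 2‑methyl‑1,3‑dioxan‑2‑yl radical undergoes β‑scission of the O–C3 bond (the secondary ring radical next to quaternary C4 is favoured over the primary C19 radical, with C=O formation as driving force), the C3 radical takes hydrogen from the thiol to form the C3–H bond, and the thiyl radical is reduced by the 4CzIPN radical anion and reprotonated by quinuclidinium; the closest known reaction type is the thermal, peroxide‑initiated, thiol‑catalysed radical‑chain redox rearrangement of cyclic benzylidene acetals to benzoates of deoxy alcohols, here merged with photoredox/quinuclidine/thiol HAT catalysis and applied to a 2‑methyl acetal to deliver an acetate; C3 becomes CH2, so no stereocentre is formed or disturbed.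

## Compound list

1 | andrographolide, (3R,4R,5S,9R,10S,12E,14S)‑3,14,19‑trihydroxy‑ent‑labda‑8(17),12‑dien‑16,15‑olide (3‑OH, C19 and C20 on the α face, H5 and H9 β) | C=C1CC[C@@H]2[C@](C)(CO)[C@H](O)CC[C@@]2(C)[C@@H]1C/C=C1/C(=O)OC[C@H]1O | starting material
2 | 1,1‑dimethoxyethane (acetaldehyde dimethyl acetal) | CC(OC)OC | starting material
3 | 3,19‑O‑[(R)‑ethylidene]andrographolide (1,3‑dioxane across O3 and O19, acetal methyl equatorial, 14S‑OH free) | C=C1CC[C@@H]2[C@]3(C)CO[C@@H](C)O[C@@H]3CC[C@@]2(C)[C@@H]1C/C=C1/C(=O)OC[C@H]1O | intermediate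
4 | 14‑O‑acetyl‑3,19‑O‑[(R)‑ethylidene]andrographolide (14S acetate, 12E) | C=C1CC[C@@H]2[C@]3(C)CO[C@@H](C)O[C@@H]3CC[C@@]2(C)[C@@H]1C/C=C1/C(=O)OC[C@H]1OC(C)=O | intermediate
5 | 14‑deoxy‑3,19‑O‑[(R)‑ethylidene]andrographolide (3R,4R,5S,9R,10S; 13(14)‑butenolide) | C=C1CC[C@@H]2[C@]3(C)CO[C@@H](C)O[C@@H]3CC[C@@]2(C)[C@@H]1CCC1=CCOC1=O | intermediate
6 | 19‑acetoxy‑ent‑labda‑8(17),13‑dien‑16,15‑olide, i.e. {(1R,4aS,5R,8aS)‑1,4a‑dimethyl‑6‑methylidene‑5‑[2‑(2‑oxo‑2,5‑dihydrofuran‑3‑yl)ethyl]decahydronaphthalen‑1‑yl}methyl acetate | C=C1CC[C@@H]2[C@](C)(COC(C)=O)CCC[C@@]2(C)[C@@H]1CCC1=CCOC1=O | target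

## Step count and risks

Total steps: 3. Longest linear sequence: 3.

**Most likely to fail, first: step 3 (the proposed new isomerisation).** The possible failures are:
- β‑scission too slow relative to hydrogen return from the thiol;
- cleavage of O–C19 instead of O–C3, giving the 3‑acetoxy‑19‑deoxy isomer;
- addition of the acetal radical to a butenolide of a second molecule;
- thiyl‑radical or base chemistry at the 8(17) alkene or the butenolide.

The fallback uses known chemistry, sets out from 5 and comes back at 6. Aqueous acetic acid in THF at 40 °C removes the acetal to give 14‑deoxyandrographolide F1. Ac2O (1.1 equiv) in pyridine at 0 °C acetylates the primary hydroxyl only, giving 19‑O‑acetyl‑14‑deoxyandrographolide F2. Phenyl chlorothionoformate with DMAP and pyridine in CH2Cl2 gives 19‑O‑acetyl‑14‑deoxy‑3‑O‑(phenoxythiocarbonyl)andrographolide F3. Barton–McCombie deoxygenation (Bu3SnH, AIBN, toluene, 90 °C) then gives 6.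

**Second: step 2 (SN2′ hydride reduction).** The risks are further reduction of the new butenolide or of the lactone carbonyl, and incomplete elimination. The fallback sets out from 3, isolated by stopping step 1 before the anhydride is added, and comes back at 5. It is a reductive 1,3‑transposition of the free allylic alcohol. Mitsunobu reaction with 2‑nitrobenzenesulfonylhydrazide (PPh3, DEAD, THF, −30 °C) gives, with inversion at C14, the 14‑(N‑amino‑2‑nitrobenzenesulfonamido) adduct F4. On warming to rt this loses the sulfinic acid to give the allylic 14‑diazenyl compound F5. Retro‑ene loss of N2 delivers hydrogen to C12 and places the alkene at C13–C14, giving 5.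

**Third: step 1 (one‑flask acetalisation and acetylation).** The risks are a mixed acyclic acetal at O14 and base‑induced loss of the 14‑acetate to the 11,13‑diene. The fallback sets out from 1 and comes back at 5, and moves the acetal to after the C14 deoxygenation. Ac2O with DMAP in pyridine gives 3,14,19‑tri‑O‑acetylandrographolide F6. NaBH4 in THF/MeOH at −20 to 0 °C gives 3,19‑di‑O‑acetyl‑14‑deoxyandrographolide F7. K2CO3 in MeOH at 0 °C gives 14‑deoxyandrographolide F1, the diol already described. Acetalisation with 2 and PPTS in THF at 40 °C gives 5.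

## Further compounds

F1 | step 3 | 14‑deoxyandrographolide | C=C1CC[C@@H]2[C@](C)(CO)[C@H](O)CC[C@@]2(C)[C@@H]1CCC1=CCOC1=O
F2 | step 3 | 19‑O‑acetyl‑14‑deoxyandrographolide | C=C1CC[C@@H]2[C@](C)(COC(C)=O)[C@H](O)CC[C@@]2(C)[C@@H]1CCC1=CCOC1=O
F3 | step 3 | 19‑O‑acetyl‑14‑deoxy‑3‑O‑(phenoxythiocarbonyl)andrographolide | C=C1CC[C@@H]2[C@](C)(COC(C)=O)[C@H](OC(=S)Oc3ccccc3)CC[C@@]2(C)[C@@H]1CCC1=CCOC1=O
F4 | step 2 | (14R)‑14‑(N‑amino‑2‑nitrobenzenesulfonamido)‑14‑deoxy‑3,19‑O‑[(R)‑ethylidene]andrographolide | C=C1CC[C@@H]2[C@]3(C)CO[C@@H](C)O[C@@H]3CC[C@@]2(C)[C@@H]1C/C=C1/C(=O)OC[C@@H]1N(N)S(=O)(=O)c1ccccc1[N+](=O)[O-]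
F5 | step 2 | (14R)‑14‑diazenyl‑14‑deoxy‑3,19‑O‑[(R)‑ethylidene]andrographolide | C=C1CC[C@@H]2[C@]3(C)CO[C@@H](C)O[C@@H]3CC[C@@]2(C)[C@@H]1C/C=C1/C(=O)OC[C@@H]1N=N
F6 | step 1 | 3,14,19‑tri‑O‑acetylandrographolide | C=C1CC[C@@H]2[C@](C)(COC(C)=O)[C@H](OC(C)=O)CC[C@@]2(C)[C@@H]1C/C=C1/C(=O)OC[C@H]1OC(C)=O
F7 | step 1 | 3,19‑di‑O‑acetyl‑14‑deoxyandrographolide | C=C1CC[C@@H]2[C@](C)(COC(C)=O)[C@H](OC(C)=O)CC[C@@]2(C)[C@@H]1CCC1=CCOC1=O
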